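Its constants are assumed.

At late times the flask holds what its substrate did on the way down, so the target share is a sum over that fall, taken between two steps that compete for substrate.

substrate 0.050 M; reagent in the second phase 1.10 equiv; time 2.0 h; volume of the second phase over the first 1.0

    reagent in the reaction phase ⇌ reagent in the second phase, rate k1*([reagent in the reaction phase] - [reagent in the second phase]/K1) per volume of the first phase (K1 = 1.27, k1 = 0.133 /s)
    substrate + reagent in the reaction phase → target (k2 = 0.0348 /M/s)
    reagent in the reaction phase + target ⇌ idle adduct, settled at all times (K3 = 62.4 /M)
    2 substrate → homo dimer (k4 = 0.166 /M/s)

- percent here means substrate units held: one homo dimer counts as two
- what is said of target includes idle adduct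
- a doubled species enters its step squared and goes two at a time
- in the second phase: reagent in the second phase; everything else is in the first
- charges count per volume of the first phase; a concentration in a rate is the amount of a species over the volume of its own phase; every rate counts per litre of the first phase
- run time (flask): 2.0 h

* the target and idle adduct together standing at 2.0 h, as a percentage of the substrate charged
* the change that raises the amount of target and idle adduct together at 2.0 h, in percent of the substrate charged most ("none" if none brings more than 2 percentage points) (blue / red / none)
* amount of target and idle adduct together at 2.0 h, in percent of the substrate charged, after red

With reagent steady, the target step is pseudo-first-order in substrate, and the sum has a closed form. The share is the crossover concentration over c(substrate) charged, times the ln of one plus the inverse of that fraction. The crossover concentration is the target step's constant times c(reagent in the reaction phase), over 2 times the dimer step's constant. The two constants must be known well: an error in their ratio passes into the share with weight 0.686. The partition ratio counts too, by setting c(reagent in the reaction phase). The transfer coefficient hardly counts, because balance comes within about 4.21 s, less than the first dimer half-life of 60.2 s. Run time counts little, because the tail's time of 0.329 h is shorter than 2.0 h. With equivalents held, c(substrate) charged cancels from the fraction.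

My reckoning joins the two ends. At the start, c(reagent in the reaction phase) at balance is 0.0242 M, so the crossover concentration is 0.00254 M, the c(substrate) at which the two steps use substrate equally, and the share is 15.4%. At the late end each target has taken one reagent, and part of it holds a second as idle adduct, by an amount that depends on the late c(reagent in the reaction phase). A first pass, with that part taken at the starting balance, puts this concentration at 0.0188 M; there a fraction 0.540 of target is bound, so my late c(reagent in the reaction phase) is 0.0190 M and the share 13.0%. Midway, I commit to 14.2%. The same reckoning for blue starts at 24.2%, reaches a late c(reagent in the reaction phase) of 0.0393 M with a share of 21.2%, and gives 22.7% midway, more than the plain flask. The transfer coefficient stands outside the crossover concentration, so I expect red to stay near my figure.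

The forecast gave 14.1%, 14.3% after red and blue as best, holding that “Doubling the reagent roughly doubles free reagent”.

The flask gives 14.1%, and 14.3% after red; blue is best, gaining 8.4 percentage points against 0.14 points for red. The dimer step made 42.9% of turnover, each turn taking two substrate, against 14.1% for the target step. Half of the dimer turnover was done within 0.786 min, less than the substrate half-life of 0.37 h by the target step at 0.00115 h.

In the neighbour flask, charged with 0.013 M, the crossover concentration from its reading of 0.00534 M is 5.60 × 10⁻⁴ M, and the sum down to its 1.4% of substrate gives 12.5%. The computed result is 13.3%.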